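**Retrosynthetic overview**

Numbering used (terpenoid style): ring A = C1–C5 + C10, ring B = C5–C10; C3 carries Br, C4 carries CH3 and the side chain C12–C16, C8 carries the exocyclic CH2 (C17), C9 carries C11H2–Ar, C10 carries CH3; the target is (3R,4R,5S,9R,10S).
Last operations: saponification of ArOAc/CO2Me ⇐ cross-metathesis that turns a but-3-enyl group on C4 into the 4-methylpent-3-enyl chain.
Key disconnection: C4–C5 (closes ring A) and, in the same cascade, C9–C10 (closes ring B); ring A forms first, ring B second, from an acyclic chain carrying Br on C3, a trifluoroacetate on C4, an (E)-C5=C10 olefin and a (Z)-allylsilane C9=C8–C17H2SiMe3.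
Feature that allows this: Br on C3 is vicinal and anti to the new bond at the quaternary C4, rings A/B are trans-fused all-chair with equatorial Br, side chain and CH2Ar, and the C8=C17 methylene sits next to C9 – the imprint of anti opening of a C3/C4 bromonium ion at its tertiary carbon, followed by a chair–chair cation–olefin cascade ended by loss of a group from C17.
Precursor: geranyl bromide + C3 alkyne unit; SeO2 oxidation at C12 and Sharpless epoxidation fix C3/C4; C12 is allylated; carbocupration (CH2SiMe3) and Negishi benzylation build the allylsilane and bring in the arene; bromide then opens the epoxide at C3.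

Key step: step 13

Remark: compounds 1, 2 and 12 are taken as commercial; the side-chain olefin is deliberately carried as a non-nucleophilic terminal vinyl group through the cationic step.

**Route**

Step 1
Reactants: 1 geranyl bromide [(2E)-1-bromo-3,7-dimethylocta-2,6-diene]; 2 trimethyl(prop-1-yn-1-yl)silane
Product: 4 trimethyl[(5E)-6,10-dimethylundeca-5,9-dien-1-yn-1-yl]silane, via lithiated silylpropyne 3 (not isolated)
Conditions: 2, n-BuLi, TMEDA, Et2O, 0 °C; then 1, −78 °C → rt
Reagents that add atoms: none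
Why: Propargylic lithiation of 2 and SN2 displacement of the primary allylic bromide (alkylation of a propargylic organolithium) should give the 1,5-enyne with the (E)-olefin untouched, the silyl group blocking metalation at the alkyne terminus.

Step 2
Reactants: 4 trimethyl[(5E)-6,10-dimethylundeca-5,9-dien-1-yn-1-yl]silane
Product: 5 (2E,6E)-2,6-dimethyl-11-(trimethylsilyl)undeca-2,6-dien-10-yn-1-ol
Conditions: SeO2 (cat.), t-BuOOH, salicylic acid (cat.), CH2Cl2, 0 °C → rt
Reagents that add atoms: tert-butyl hydroperoxide, CC(C)(C)OO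
Why: SeO2-catalysed allylic (Riley-type) oxidation is known to hydroxylate the (E)-methyl group of the terminal isopropylidene unit of polyprenyl chains by an ene/[2,3]-sigmatropic sequence, which leaves the new trisubstituted olefin E (the oxidised carbon becomes C12).

Step 3
Reactants: 5 (2E,6E)-2,6-dimethyl-11-(trimethylsilyl)undeca-2,6-dien-10-yn-1-ol
Product: 6 [(2S,3S)-2-methyl-3-[(3E)-3-methyl-8-(trimethylsilyl)oct-3-en-7-yn-1-yl]oxiran-2-yl]methanol
Conditions: Ti(OiPr)4 (cat.), L-(+)-diisopropyl tartrate (cat.), t-BuOOH, 4 Å MS, CH2Cl2, −20 °C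
Reagents that add atoms: tert-butyl hydroperoxide, CC(C)(C)OO
Why: The Katsuki–Sharpless asymmetric epoxidation acts only on the allylic alcohol olefin and, with the L-(+)-tartrate ligand, should deliver oxygen to the face that gives the (2S,3S)-epoxide (the carbons that become C4 and C3), as for other (E)-2-methylalk-2-en-1-ols.

Step 4
Reactants: 6 [(2S,3S)-2-methyl-3-[(3E)-3-methyl-8-(trimethylsilyl)oct-3-en-7-yn-1-yl]oxiran-2-yl]methanol
Product: 8 (2S,3S)-2-(but-3-en-1-yl)-2-methyl-3-[(3E)-3-methyl-8-(trimethylsilyl)oct-3-en-7-yn-1-yl]oxirane, via epoxy triflate 7 (not isolated)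
Conditions: Tf2O, 2,6-lutidine, CH2Cl2, −78 °C; then allylMgBr, CuI (cat.), Et2O, −78 → −30 °C
Reagents that add atoms: allylmagnesium bromide, C=CC[Mg]Br
Why: A primary epoxy triflate is displaced by an allyl Grignard reagent under copper catalysis (Grignard–triflate cross-coupling) much faster than the trisubstituted epoxide is opened, so the C12–C13 bond should form with both epoxide stereocentres untouched.

Step 5
Reactants: 8 (2S,3S)-2-(but-3-en-1-yl)-2-methyl-3-[(3E)-3-methyl-8-(trimethylsilyl)oct-3-en-7-yn-1-yl]oxirane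
Product: 9 (2S,3S)-2-(but-3-en-1-yl)-2-methyl-3-[(3E)-3-methyloct-3-en-7-yn-1-yl]oxirane
Conditions: K2CO3 (cat.), MeOH, rt
Reagents that add atoms: none
Why: Carbonate-catalysed methanolysis of the alkynyl C–Si bond (protodesilylation of a silylalkyne) is mild enough to leave the epoxide intact.

Step 6
Reactants: 9 (2S,3S)-2-(but-3-en-1-yl)-2-methyl-3-[(3E)-3-methyloct-3-en-7-yn-1-yl]oxirane
Product: 11 (2S,3S)-2-(but-3-en-1-yl)-3-[(3E,7Z)-8-iodo-3-methyl-7-[(trimethylsilyl)methyl]octa-3,7-dien-1-yl]-2-methyloxirane, via alkenylcopper 10 (not isolated)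
Conditions: Me3SiCH2MgCl, CuBr·SMe2, Et2O/Me2S, −40 °C; add 9, −25 → 0 °C; then I2, THF, −40 °C
Reagents that add atoms: (trimethylsilyl)methylmagnesium chloride, C[Si](C)(C)C[Mg]Cl; iodine, II
Why: syn-Carbocupration of the terminal alkyne puts the silylmethyl group on the internal carbon (C8) and copper on the terminal carbon (C9) on the same side, and iodinolysis with retention should give the (Z)-iodide with iodine cis to CH2SiMe3.

Step 7
Reactants: 12 methyl 4-hydroxy-3-methylbenzoate
Product: 13 methyl 3-bromo-4-hydroxy-5-methylbenzoate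
Conditions: NBS, MeCN, 0 °C → rt
Reagents that add atoms: N-bromosuccinimide, O=C1CCC(=O)N1Br
Why: Electrophilic aromatic bromination of the phenol should occur at the only free activated position, ortho to the hydroxyl (para is blocked by the ester).

Step 8
Reactants: 13 methyl 3-bromo-4-hydroxy-5-methylbenzoate
Product: 14 methyl 4-(acetyloxy)-3-bromo-5-methylbenzoate
Conditions: Ac2O, pyridine, DMAP (cat.), CH2Cl2, rt
Reagents that add atoms: acetic anhydride, CC(=O)OC(C)=O
Why: O-Acetylation masks the phenol for the radical bromination, the organozinc step and the cationic step, where a free phenol oxygen could capture the C8 cation.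

Step 9
Reactants: 14 methyl 4-(acetyloxy)-3-bromo-5-methylbenzoate
Product: 15 methyl 4-(acetyloxy)-3-bromo-5-(bromomethyl)benzoate
Conditions: NBS, AIBN (cat.), PhCF3, 85 °C
Reagents that add atoms: N-bromosuccinimide, O=C1CCC(=O)N1Br
Why: Wohl–Ziegler radical bromination should functionalise the only benzylic methyl group.

Step 10
Reactants: 15 methyl 4-(acetyloxy)-3-bromo-5-(bromomethyl)benzoate; 11 (2S,3S)-2-(but-3-en-1-yl)-3-[(3E,7Z)-8-iodo-3-methyl-7-[(trimethylsilyl)methyl]octa-3,7-dien-1-yl]-2-methyloxirane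
Product: 17 methyl 4-(acetyloxy)-3-bromo-5-[(2Z,6E)-9-[(2S,3S)-3-(but-3-en-1-yl)-3-methyloxiran-2-yl]-7-methyl-3-[(trimethylsilyl)methyl]nona-2,6-dien-1-yl]benzoate, via benzylzinc bromide 16 (not isolated)
Conditions: 15, Zn dust, LiCl, THF, rt; then 11, Pd(PPh3)4 (cat.), THF, rt
Reagents that add atoms: none
Why: In this Negishi sp2–sp3 coupling zinc inserts into the benzylic C–Br bond and zerovalent palladium adds to the alkenyl iodide much faster than to the hindered aryl bromide, so the C9–C11 bond should form with retention of the olefin geometry (CH2Ar cis to CH2SiMe3) while esters, epoxide and allylsilane are tolerated.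

Step 11
Reactants: 17 methyl 4-(acetyloxy)-3-bromo-5-[(2Z,6E)-9-[(2S,3S)-3-(but-3-en-1-yl)-3-methyloxiran-2-yl]-7-methyl-3-[(trimethylsilyl)methyl]nona-2,6-dien-1-yl]benzoate
Product: 18 methyl 4-(acetyloxy)-3-bromo-5-[(2Z,6E,10R,11S)-10-bromo-11-hydroxy-7,11-dimethyl-3-[(trimethylsilyl)methyl]pentadeca-2,6,14-trien-1-yl]benzoate
Conditions: Li2NiBr4 (stock solution in THF), THF, 0 °C → rt; pH 7 buffer
Reagents that add atoms: dilithium tetrabromonickelate, [Li+].[Li+].[Ni+2].[Br-].[Br-].[Br-].[Br-]
Why: The soft, only weakly Lewis-acidic bromide source should open the trisubstituted epoxide in an SN2 manner at its less substituted carbon (C3) with inversion, giving the anti bromohydrin (C3 R, C4 S) whose C3–Br bond is the one kept in the target.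

Step 12
Reactants: 18 methyl 4-(acetyloxy)-3-bromo-5-[(2Z,6E,10R,11S)-10-bromo-11-hydroxy-7,11-dimethyl-3-[(trimethylsilyl)methyl]pentadeca-2,6,14-trien-1-yl]benzoate
Product: 19 methyl 4-(acetyloxy)-3-bromo-5-[(2Z,6E,10R,11S)-10-bromo-7,11-dimethyl-11-(trifluoroacetoxy)-3-[(trimethylsilyl)methyl]pentadeca-2,6,14-trien-1-yl]benzoate
Conditions: (CF3CO)2O, pyridine, CH2Cl2, 0 °C; used without chromatography
Reagents that add atoms: trifluoroacetic anhydride, O=C(OC(=O)C(F)(F)F)C(F)(F)F
Why: Trifluoroacetic anhydride acylates even hindered tertiary alcohols (O-acylation) under weakly basic conditions that neither close the bromohydrin back to the epoxide nor ionise the product.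

Step 13
Reactants: 19 methyl 4-(acetyloxy)-3-bromo-5-[(2Z,6E,10R,11S)-10-bromo-7,11-dimethyl-11-(trifluoroacetoxy)-3-[(trimethylsilyl)methyl]pentadeca-2,6,14-trien-1-yl]benzoate
Product: 21 methyl 4-(acetyloxy)-3-bromo-5-{[(1R,4aS,5R,6R,8aS)-6-bromo-5-(but-3-en-1-yl)-5,8a-dimethyl-2-methylidenedecahydronaphthalen-1-yl]methyl}benzoate, via bromiranium ion 20 (not isolated)
Conditions: (CF3)2CHOH (high dilution), 2,6-di-tert-butyl-4-methylpyridine, 0 °C → rt
Reagents that add atoms: none
Why: In the ionising, non-nucleophilic solvent the tertiary trifluoroacetate should leave with anchimeric assistance of the anti-periplanar bromine on C3, giving the enantiopure bromiranium ion 20, which the C5=C10 olefin opens at C4 anti to bromine; the C10 cation so formed is captured by C9 of the allylsilane and loss of the silyl group from the β-silyl C8 cation leaves the C8=C17 methylene. The closest known reaction types are the enantiospecific bromonium-initiated polyene cyclisation started by solvolysis of an enantioenriched vicinal bromide bearing a tertiary leaving group, and the allylsilane-terminated cation–olefin cyclisation. Ring A closes by 6-endo-trig attack of the C5=C10 olefin on C4 (bond C4–C5) and ring B by 6-endo-trig attack of the allylsilane on C10 (bond C9–C10), both through chair-like transition states. C3 is carried over unchanged; C4 is fixed by double inversion (bromine displaces oxygen, C5 displaces bromine) and by the E-type geometry of the bromiranium ion inherited from the trans-epoxide, which puts CH3 axial and the butenyl chain and bromine equatorial; C5 and C10 follow from anti addition across the (E)-C5=C10 olefin in the chair–chair array (trans fusion), and C9 from the (Z)-allylsilane, whose CH2Ar group is trans to C7 and so becomes equatorial. The step needs opening of the bromiranium ion at C4 and not at C3 (secured by the cation-stabilising tertiary C4 and the six-membered chair transition state), a silent side chain (the but-3-enyl group is a non-nucleophilic monosubstituted alkene), a single olefin position on termination (β-silicon effect) and no oxygen capture of the C8 cation (the phenol is acetylated). The hindered pyridine base removes the acid that would protodesilylate the allylsilane, and high dilution suppresses bromonium transfer between olefins, which would erode the enantiomeric purity.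

Step 14
Reactants: 21 methyl 4-(acetyloxy)-3-bromo-5-{[(1R,4aS,5R,6R,8aS)-6-bromo-5-(but-3-en-1-yl)-5,8a-dimethyl-2-methylidenedecahydronaphthalen-1-yl]methyl}benzoate
Product: 22 methyl 4-(acetyloxy)-3-bromo-5-{[(1R,4aS,5R,6R,8aS)-6-bromo-5,8a-dimethyl-2-methylidene-5-(4-methylpent-3-en-1-yl)decahydronaphthalen-1-yl]methyl}benzoate
Conditions: 2-methyl-2-butene (excess), RuCl2(=CHPh)(PCy3)(H2IMes) (second-generation Grubbs catalyst, cat.), CH2Cl2, 40 °C
Reagents that add atoms: 2-methyl-2-butene, CC=C(C)C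
Why: Olefin cross-metathesis with excess 2-methyl-2-butene should convert the monosubstituted vinyl group into the isopropylidene terminus (C14=C15), whereas the hindered 1,1-disubstituted exocyclic methylene is a poor metathesis partner.

Step 15
Reactants: 22 methyl 4-(acetyloxy)-3-bromo-5-{[(1R,4aS,5R,6R,8aS)-6-bromo-5,8a-dimethyl-2-methylidene-5-(4-methylpent-3-en-1-yl)decahydronaphthalen-1-yl]methyl}benzoate
Product: 23 callophycoic acid H, 3-bromo-5-{[(1R,4aS,5R,6R,8aS)-6-bromo-5,8a-dimethyl-2-methylidene-5-(4-methylpent-3-en-1-yl)decahydronaphthalen-1-yl]methyl}-4-hydroxybenzoic acid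
Conditions: LiOH·H2O, THF/MeOH/H2O, 50 °C; then 1 M HCl
Reagents that add atoms: lithium hydroxide, [Li+].[OH-]
Why: Saponification should cleave the aryl acetate and the methyl ester, while the equatorial, neopentyl-type secondary bromide has no anti-periplanar hydrogen for E2 and is shielded against SN2.

**Compound list**

1 | geranyl bromide, (2E)-1-bromo-3,7-dimethylocta-2,6-diene | CC(C)=CCC/C(C)=C/CBr | starting material
2 | trimethyl(prop-1-yn-1-yl)silane | CC#C[Si](C)(C)C | starting material
3 | [3-(trimethylsilyl)prop-2-yn-1-yl]lithium (lithiated silylpropyne) | [Li]CC#C[Si](C)(C)C | intermediate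
4 | trimethyl[(5E)-6,10-dimethylundeca-5,9-dien-1-yn-1-yl]silane | CC(C)=CCC/C(C)=C/CCC#C[Si](C)(C)C | intermediate
5 | (2E,6E)-2,6-dimethyl-11-(trimethylsilyl)undeca-2,6-dien-10-yn-1-ol | OC/C(C)=C/CC/C(C)=C/CCC#C[Si](C)(C)C | intermediate
6 | [(2S,3S)-2-methyl-3-[(3E)-3-methyl-8-(trimethylsilyl)oct-3-en-7-yn-1-yl]oxiran-2-yl]methanol | OC[C@]1(C)O[C@H]1CC/C(C)=C/CCC#C[Si](C)(C)C | intermediate
7 | [(2S,3S)-2-methyl-3-[(3E)-3-methyl-8-(trimethylsilyl)oct-3-en-7-yn-1-yl]oxiran-2-yl]methyl trifluoromethanesulfonate (epoxy triflate) | FC(F)(F)S(=O)(=O)OC[C@]1(C)O[C@H]1CC/C(C)=C/CCC#C[Si](C)(C)C | intermediate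
8 | (2S,3S)-2-(but-3-en-1-yl)-2-methyl-3-[(3E)-3-methyl-8-(trimethylsilyl)oct-3-en-7-yn-1-yl]oxirane | C=CCC[C@]1(C)O[C@H]1CC/C(C)=C/CCC#C[Si](C)(C)C | intermediate
9 | (2S,3S)-2-(but-3-en-1-yl)-2-methyl-3-[(3E)-3-methyloct-3-en-7-yn-1-yl]oxirane | C=CCC[C@]1(C)O[C@H]1CC/C(C)=C/CCC#C | intermediate
10 | {(1Z,5E)-8-[(2S,3S)-3-(but-3-en-1-yl)-3-methyloxiran-2-yl]-6-methyl-2-[(trimethylsilyl)methyl]octa-1,5-dien-1-yl}copper (alkenylcopper) | C=CCC[C@]1(C)O[C@H]1CC/C(C)=C/CC/C(C[Si](C)(C)C)=C/[Cu] | intermediate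
11 | (2S,3S)-2-(but-3-en-1-yl)-3-[(3E,7Z)-8-iodo-3-methyl-7-[(trimethylsilyl)methyl]octa-3,7-dien-1-yl]-2-methyloxirane | C=CCC[C@]1(C)O[C@H]1CC/C(C)=C/CC/C(C[Si](C)(C)C)=C/I | intermediate
12 | methyl 4-hydroxy-3-methylbenzoate | COC(=O)c1ccc(O)c(C)c1 | starting material
13 | methyl 3-bromo-4-hydroxy-5-methylbenzoate | COC(=O)c1cc(C)c(O)c(Br)c1 | intermediate
14 | methyl 4-(acetyloxy)-3-bromo-5-methylbenzoate | COC(=O)c1cc(C)c(OC(C)=O)c(Br)c1 | intermediate
15 | methyl 4-(acetyloxy)-3-bromo-5-(bromomethyl)benzoate | COC(=O)c1cc(CBr)c(OC(C)=O)c(Br)c1 | intermediate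
16 | {[2-(acetyloxy)-3-bromo-5-(methoxycarbonyl)phenyl]methyl}zinc bromide (benzylzinc bromide) | COC(=O)c1cc(C[Zn]Br)c(OC(C)=O)c(Br)c1 | intermediate
17 | methyl 4-(acetyloxy)-3-bromo-5-[(2Z,6E)-9-[(2S,3S)-3-(but-3-en-1-yl)-3-methyloxiran-2-yl]-7-methyl-3-[(trimethylsilyl)methyl]nona-2,6-dien-1-yl]benzoate | C=CCC[C@]1(C)O[C@H]1CC/C(C)=C/CC/C(C[Si](C)(C)C)=C/Cc1cc(C(=O)OC)cc(Br)c1OC(C)=O | intermediate
18 | methyl 4-(acetyloxy)-3-bromo-5-[(2Z,6E,10R,11S)-10-bromo-11-hydroxy-7,11-dimethyl-3-[(trimethylsilyl)methyl]pentadeca-2,6,14-trien-1-yl]benzoate | C=CCC[C@](C)(O)[C@H](Br)CC/C(C)=C/CC/C(C[Si](C)(C)C)=C/Cc1cc(C(=O)OC)cc(Br)c1OC(C)=O | intermediate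
19 | methyl 4-(acetyloxy)-3-bromo-5-[(2Z,6E,10R,11S)-10-bromo-7,11-dimethyl-11-(trifluoroacetoxy)-3-[(trimethylsilyl)methyl]pentadeca-2,6,14-trien-1-yl]benzoate | C=CCC[C@](C)(OC(=O)C(F)(F)F)[C@H](Br)CC/C(C)=C/CC/C(C[Si](C)(C)C)=C/Cc1cc(C(=O)OC)cc(Br)c1OC(C)=O | intermediate
20 | (2R,3R)-3-[(3E,7Z)-9-[2-(acetyloxy)-3-bromo-5-(methoxycarbonyl)phenyl]-3-methyl-7-[(trimethylsilyl)methyl]nona-3,7-dien-1-yl]-2-(but-3-en-1-yl)-2-methylbromiranium trifluoroacetate (bromiranium ion) | C=CCC[C@@]1(C)[Br+][C@@H]1CC/C(C)=C/CC/C(C[Si](C)(C)C)=C/Cc1cc(C(=O)OC)cc(Br)c1OC(C)=O.[O-]C(=O)C(F)(F)F | intermediate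
21 | methyl 4-(acetyloxy)-3-bromo-5-{[(1R,4aS,5R,6R,8aS)-6-bromo-5-(but-3-en-1-yl)-5,8a-dimethyl-2-methylidenedecahydronaphthalen-1-yl]methyl}benzoate | C=C1CC[C@@H]2[C@@](C)(CCC=C)[C@H](Br)CC[C@@]2(C)[C@@H]1Cc1cc(C(=O)OC)cc(Br)c1OC(C)=O | intermediate
22 | methyl 4-(acetyloxy)-3-bromo-5-{[(1R,4aS,5R,6R,8aS)-6-bromo-5,8a-dimethyl-2-methylidene-5-(4-methylpent-3-en-1-yl)decahydronaphthalen-1-yl]methyl}benzoate | C=C1CC[C@@H]2[C@@](C)(CCC=C(C)C)[C@H](Br)CC[C@@]2(C)[C@@H]1Cc1cc(C(=O)OC)cc(Br)c1OC(C)=O | intermediate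
23 | callophycoic acid H, 3-bromo-5-{[(1R,4aS,5R,6R,8aS)-6-bromo-5,8a-dimethyl-2-methylidene-5-(4-methylpent-3-en-1-yl)decahydronaphthalen-1-yl]methyl}-4-hydroxybenzoic acid | C=C1CC[C@@H]2[C@@](C)(CCC=C(C)C)[C@H](Br)CC[C@@]2(C)[C@@H]1Cc1cc(C(=O)O)cc(Br)c1O | target

**Step count and risks**

Total step count: 15. Longest linear sequence: 12 steps (steps 1–6 and 10–15, from 1 to 23).

Steps most likely to fail:

Step 13 (key step). What may go wrong: ionisation of the trifluoroacetate in the protic medium may be too slow, or the acid released may protodesilylate the allylsilane before the cascade ends. Fallback: it sets out from bromohydrin 18 and returns to the route at 21, so that step 12 is not needed. The tertiary alcohol is sulfonylated in an aprotic medium (Tf2O, 2,6-di-tert-butyl-4-methylpyridine, CH2Cl2, −78 °C). The resulting tertiary triflate F1 cannot persist and should ionise at once, irreversibly and without free acid, to the same bromiranium ion 20 (as its triflate salt), which then closes rings A and B as in the main route.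

Step 11. What may go wrong: bromide may attack the tertiary instead of the secondary epoxide carbon, or Lewis-acid activation may start an epoxide-initiated cyclisation. Fallback: it sets out from epoxide 17 and returns to the route at 21, replacing steps 11–13. The epoxide is opened on purpose in the Markovnikov sense (MgBr2·OEt2, Et2O, −20 °C; bromide enters at C4 with inversion) to give the regioisomeric anti bromohydrin F2 (tertiary bromide, secondary alcohol). Treatment with Tf2O and 2,6-di-tert-butyl-4-methylpyridine in CH2Cl2 at −78 °C gives the secondary triflate F3, which is displaced intramolecularly by the neighbouring tertiary bromine. Both anti bromohydrin regioisomers converge on the same bromiranium ion 20, which cyclises to 21.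

Step 6. What may go wrong: the magnesium halide that accompanies the organocopper reagent may open or rearrange the trisubstituted epoxide, or the addition may be sluggish. Fallback: it sets out from allylic alcohol 5 and returns to the route at 11, replacing steps 3–6, so that the carbocupration is run before the epoxide exists. Desilylation of 5 (K2CO3, MeOH) gives the terminal alkynol F4. One extra equivalent of Me3SiCH2MgCl converts its hydroxyl into the magnesium alkoxide, and carbocupration with Me3SiCH2Cu·MgBrCl gives the alkenylcopper alkoxide F5. Iodinolysis of F5 gives the iodo-allylsilane alcohol F6. Sharpless epoxidation of F6 (Ti(OiPr)4, L-(+)-diisopropyl tartrate, t-BuOOH) gives the epoxy alcohol F7. Triflation (Tf2O, 2,6-lutidine, −78 °C) gives the epoxy triflate F8, and copper-catalysed displacement with allylMgBr at −78 °C gives 11.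

Further compounds
F1 | step 13 | methyl 4-(acetyloxy)-3-bromo-5-[(2Z,6E,10R,11S)-10-bromo-7,11-dimethyl-11-[(trifluoromethanesulfonyl)oxy]-3-[(trimethylsilyl)methyl]pentadeca-2,6,14-trien-1-yl]benzoate (tertiary triflate) | C=CCC[C@](C)(OS(=O)(=O)C(F)(F)F)[C@H](Br)CC/C(C)=C/CC/C(C[Si](C)(C)C)=C/Cc1cc(C(=O)OC)cc(Br)c1OC(C)=O
F2 | step 11 | methyl 4-(acetyloxy)-3-bromo-5-[(2Z,6E,10S,11R)-11-bromo-10-hydroxy-7,11-dimethyl-3-[(trimethylsilyl)methyl]pentadeca-2,6,14-trien-1-yl]benzoate (regioisomeric anti bromohydrin) | C=CCC[C@@](C)(Br)[C@@H](O)CC/C(C)=C/CC/C(C[Si](C)(C)C)=C/Cc1cc(C(=O)OC)cc(Br)c1OC(C)=O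
F3 | step 11 | methyl 4-(acetyloxy)-3-bromo-5-[(2Z,6E,10S,11R)-11-bromo-7,11-dimethyl-10-[(trifluoromethanesulfonyl)oxy]-3-[(trimethylsilyl)methyl]pentadeca-2,6,14-trien-1-yl]benzoate (secondary triflate) | C=CCC[C@@](C)(Br)[C@@H](OS(=O)(=O)C(F)(F)F)CC/C(C)=C/CC/C(C[Si](C)(C)C)=C/Cc1cc(C(=O)OC)cc(Br)c1OC(C)=O
F4 | step 6 | (2E,6E)-2,6-dimethylundeca-2,6-dien-10-yn-1-ol (terminal alkynol) | OC/C(C)=C/CC/C(C)=C/CCC#C
F5 | step 6 | chloromagnesium (2E,6E,10Z)-11-cuprio-2,6-dimethyl-10-[(trimethylsilyl)methyl]undeca-2,6,10-trien-1-olate (alkenylcopper alkoxide) | [O-]C/C(C)=C/CC/C(C)=C/CC/C(C[Si](C)(C)C)=C/[Cu].[Mg+2].[Cl-]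
F6 | step 6 | (2E,6E,10Z)-11-iodo-2,6-dimethyl-10-[(trimethylsilyl)methyl]undeca-2,6,10-trien-1-ol (iodo-allylsilane alcohol) | OC/C(C)=C/CC/C(C)=C/CC/C(C[Si](C)(C)C)=C/I
F7 | step 6 | [(2S,3S)-3-[(3E,7Z)-8-iodo-3-methyl-7-[(trimethylsilyl)methyl]octa-3,7-dien-1-yl]-2-methyloxiran-2-yl]methanol (epoxy alcohol) | OC[C@]1(C)O[C@H]1CC/C(C)=C/CC/C(C[Si](C)(C)C)=C/I
F8 | step 6 | [(2S,3S)-3-[(3E,7Z)-8-iodo-3-methyl-7-[(trimethylsilyl)methyl]octa-3,7-dien-1-yl]-2-methyloxiran-2-yl]methyl trifluoromethanesulfonate (epoxy triflate) | FC(F)(F)S(=O)(=O)OC[C@]1(C)O[C@H]1CC/C(C)=C/CC/C(C[Si](C)(C)C)=C/I
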